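**Retrosynthetic overview**
- Target ⇒ one-pot acidic removal of two aryl MOM ethers and one TBS ether from the fully protected (Z,Z)-diene.
- C12′–C13′ bond and the 11Z alkene ⇒ proposed silver-catalysed Z-selective hydroalkylation of a terminal 1,4-enyne with the 9-BBN borane of (S)-pent-4-en-2-ol TBS ether (stereocentre bought from the chiral pool).
- C7′–C8′ bond and the 8Z alkene ⇒ the same hydroalkylation on a C5 linchpin, mono-silylated penta-1,4-diyne, with the 9-BBN borane of a 7-arylhept-1-ene.
- Aryl heptene ⇒ Kumada coupling of MOM-protected 5-bromoresorcinol with hept-6-enylmagnesium bromide; linchpin ⇒ ethynyl Grignard plus a silyl propargyl bromide.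
- Rings: the only ring (the resorcinol) is bought intact; no ring is formed.

Assumption: the target is the (16S) alcohol encoded by the SMILES (side chain numbered C1′ at the ring to C17′ at the methyl), and the four building blocks 3, 6, 7 and 12 are bought.

**Step 1**
Reactants: 1 5-bromobenzene-1,3-diol (5-bromoresorcinol)
Product: 2 1-bromo-3,5-bis(methoxymethoxy)benzene
Conditions: MOMCl (2.5 equiv), i-Pr2NEt (3 equiv), CH2Cl2, 0 °C to rt
Reagents that add atoms: chloromethyl methyl ether (MOMCl), COCCl
Why: Williamson-type O-alkylation of both phenols by the reactive α-chloro ether gives the bis-MOM ether, which is stable to Grignard, borane and fluoride chemistry and is removed by acid at the end.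

**Step 2**
Reactants: 2 1-bromo-3,5-bis(methoxymethoxy)benzene, 3 7-bromohept-1-ene
Product: 5 1-(hept-6-en-1-yl)-3,5-bis(methoxymethoxy)benzene, via hept-6-enylmagnesium bromide 4 (not isolated)
Conditions: 3, Mg, THF, 40 °C; then 2, PdCl2(dppf) (2 mol %), THF, 50 °C [dppf = 1,1′-bis(diphenylphosphino)ferrocene]
Reagents that add atoms: none
Why: Kumada–Corriu coupling in which the wide-bite-angle dppf ligand makes reductive elimination of the primary alkyl–aryl palladium species faster than β-hydride elimination, while MOM ethers and the remote terminal alkene are inert to the Grignard reagent.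

**Step 3**
Reactants: 6 ethynylmagnesium bromide (0.5 M in THF), 7 (3-bromoprop-1-yn-1-yl)tri(propan-2-yl)silane
Product: 8 penta-1,4-diyn-1-yltri(propan-2-yl)silane
Conditions: 6 (2 equiv), CuCl (5 mol %), THF, 0 to 50 °C
Reagents that add atoms: none
Why: Copper-catalysed alkynyl–propargyl coupling (SN2 displacement of the propargylic bromide by the alkynyl Grignard reagent), the standard entry to 1,4-diynes, with the robust Si(i-Pr)3 cap leaving only one reactive C–H terminus.

**Step 4**
Reactants: 5 1-(hept-6-en-1-yl)-3,5-bis(methoxymethoxy)benzene, 8 penta-1,4-diyn-1-yltri(propan-2-yl)silane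
Product: 10 {(4Z)-12-[3,5-bis(methoxymethoxy)phenyl]dodec-4-en-1-yn-1-yl}tri(propan-2-yl)silane, via B-(7-arylheptyl)-9-borabicyclo[3.3.1]nonane 9 (not isolated)
Conditions: 5, 9-BBN (1.05 equiv), THF, 0 °C to rt; then 8 (1.5 equiv), (IPr)AgCl (5 mol %), KOMe (10 mol %), MeOH (3 equiv), THF, 40 °C [IPr = 1,3-bis(2,6-diisopropylphenyl)imidazol-2-ylidene]
Reagents that add atoms: none
Why: Proposed new method: silver-catalysed anti-Markovnikov hydroalkylation of a skipped 1,4-diyne, in which (IPr)AgOMe (from (IPr)AgCl and KOMe) metalates only the free C–H terminus to a monovalent silver acetylide that passes its alkynyl group to the Lewis-acidic B-alkyl-9-BBN to give an alkynyl(trialkyl)borate; protonation of the internal alkyne carbon by MeOH triggers an anti 1,2-metalate shift of the primary alkyl group from boron to the terminal carbon, and stereoretentive protodeboronation of the resulting α-alkyl alkenylborane by MeOH releases the alkene with the new alkyl group and the propargylic CH2 cis, so the C7′–C8′ bond and the 8Z geometry are set stereospecifically; only catalytic methoxide is present and it is held as methoxyborate, which is why the base-labile bis-propargylic CH2 and the silyl cap should survive; closest known reaction type: electrophile-induced 1,2-metalate rearrangement of alkynyl(trialkyl)borates (Binger–Köster/Zweifel type) and silver-catalysed hydroalkylation of simple terminal alkynes with B-alkyl-9-BBN reagents, not yet shown on 1,4-diynes or used iteratively on a C5 linchpin.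

**Step 5**
Reactants: 10 {(4Z)-12-[3,5-bis(methoxymethoxy)phenyl]dodec-4-en-1-yn-1-yl}tri(propan-2-yl)silane
Product: 11 1-[(8Z)-dodec-8-en-11-yn-1-yl]-3,5-bis(methoxymethoxy)benzene
Conditions: TBAF, AcOH (1:1, 1.5 equiv), THF, 0 °C to rt
Reagents that add atoms: none
Why: Fluoride-mediated protodesilylation of the alkynylsilane, buffered with acetic acid so the medium stays non-basic and the 1,4-enyne does not isomerise to an allene, while MOM ethers and the Z-alkene are untouched.

**Step 6**
Reactants: 12 (S)-pent-4-en-2-ol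
Product: 13 tert-butyldimethyl{[(2S)-pent-4-en-2-yl]oxy}silane
Conditions: TBSCl, imidazole, CH2Cl2, rt
Reagents that add atoms: tert-butyldimethylsilyl chloride (TBSCl), CC(C)(C)[Si](C)(C)Cl
Why: Imidazole-promoted silylation (Corey protocol) of the secondary alcohol, which does not touch the chiral-pool (S) stereocentre that becomes C16′ of the target.

**Step 7**
Reactants: 13 tert-butyldimethyl{[(2S)-pent-4-en-2-yl]oxy}silane, 11 1-[(8Z)-dodec-8-en-11-yn-1-yl]-3,5-bis(methoxymethoxy)benzene
Product: 15 tert-butyl{[(2S,6Z,9Z)-17-[3,5-bis(methoxymethoxy)phenyl]heptadeca-6,9-dien-2-yl]oxy}dimethylsilane, via B-(4-silyloxypentyl)-9-borabicyclo[3.3.1]nonane 14 (not isolated)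
Conditions: 13 (1.6 equiv), 9-BBN (1.5 equiv), THF, 0 °C to rt; then 11 (1.0 equiv), (IPr)AgCl (5 mol %), KOMe (10 mol %), MeOH (3 equiv), THF, 40 °C
Reagents that add atoms: none
Why: Proposed new method: second use of the silver-catalysed hydroalkylation, now on a 1-en-4-yne, where the same sequence (monovalent silver acetylide, alkynylborate, proton-triggered anti 1,2-metalate shift of the primary alkyl group, stereoretentive protodeboronation) forms the C12′–C13′ bond and the 11Z alkene; no free B–H remains because 13 is in excess over 9-BBN, so the existing 8Z alkene is not hydroborated, the doubly activated CH2 sees only borate-bound catalytic methoxide, and the remote (S)-carbinol centre is not involved; closest known reaction type: alkynylborate 1,2-metalate rearrangement and silver-catalysed alkyne hydroalkylation with alkyl-9-BBN reagents, not yet shown for skipped enynes as a route to (Z,Z)-1,4-dienes.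

**Step 8**
Reactants: 15 tert-butyl{[(2S,6Z,9Z)-17-[3,5-bis(methoxymethoxy)phenyl]heptadeca-6,9-dien-2-yl]oxy}dimethylsilane
Product: 16 hansfordiol D, 5-[(8Z,11Z,16S)-16-hydroxyheptadeca-8,11-dien-1-yl]benzene-1,3-diol
Conditions: HCl (1.25 M in MeOH), 40 °C, argon
Reagents that add atoms: none
Why: Acid-catalysed methanolysis (transacetalisation of both MOM acetals and solvolysis of the silyl ether) unmasks all three hydroxyl groups in one operation, and the isolated Z-alkenes and the carbinol stereocentre are inert to dilute methanolic HCl.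

**Compound list**
1 | 5-bromobenzene-1,3-diol | Oc1cc(O)cc(Br)c1 | starting material
2 | 1-bromo-3,5-bis(methoxymethoxy)benzene | COCOc1cc(Br)cc(OCOC)c1 | intermediate
3 | 7-bromohept-1-ene | C=CCCCCCBr | starting material
4 | hept-6-en-1-ylmagnesium bromide | C=CCCCCC[Mg]Br | intermediate
5 | 1-(hept-6-en-1-yl)-3,5-bis(methoxymethoxy)benzene | C=CCCCCCc1cc(OCOC)cc(OCOC)c1 | intermediate
6 | ethynylmagnesium bromide | C#C[Mg]Br | starting material
7 | (3-bromoprop-1-yn-1-yl)tri(propan-2-yl)silane | CC(C)[Si](C(C)C)(C(C)C)C#CCBr | starting material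
8 | penta-1,4-diyn-1-yltri(propan-2-yl)silane | CC(C)[Si](C(C)C)(C(C)C)C#CCC#C | intermediate
9 | 9-{7-[3,5-bis(methoxymethoxy)phenyl]heptyl}-9-borabicyclo[3.3.1]nonane | COCOc1cc(OCOC)cc(CCCCCCCB2C3CCCC2CCC3)c1 | intermediate
10 | {(4Z)-12-[3,5-bis(methoxymethoxy)phenyl]dodec-4-en-1-yn-1-yl}tri(propan-2-yl)silane | CC(C)[Si](C(C)C)(C(C)C)C#CC/C=C\CCCCCCCc1cc(OCOC)cc(OCOC)c1 | intermediate
11 | 1-[(8Z)-dodec-8-en-11-yn-1-yl]-3,5-bis(methoxymethoxy)benzene | C#CC/C=C\CCCCCCCc1cc(OCOC)cc(OCOC)c1 | intermediate
12 | (S)-pent-4-en-2-ol | C[C@H](O)CC=C | starting material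
13 | tert-butyldimethyl{[(2S)-pent-4-en-2-yl]oxy}silane | C[C@H](O[Si](C)(C)C(C)(C)C)CC=C | intermediate
14 | 9-[(4S)-4-{[tert-butyl(dimethyl)silyl]oxy}pentyl]-9-borabicyclo[3.3.1]nonane | C[C@H](O[Si](C)(C)C(C)(C)C)CCCB1C2CCCC1CCC2 | intermediate
15 | tert-butyl{[(2S,6Z,9Z)-17-[3,5-bis(methoxymethoxy)phenyl]heptadeca-6,9-dien-2-yl]oxy}dimethylsilane | C[C@H](O[Si](C)(C)C(C)(C)C)CCC/C=C\C/C=C\CCCCCCCc1cc(OCOC)cc(OCOC)c1 | intermediate
16 | hansfordiol D, 5-[(8Z,11Z,16S)-16-hydroxyheptadeca-8,11-dien-1-yl]benzene-1,3-diol | C[C@H](O)CCC/C=C\C/C=C\CCCCCCCc1cc(O)cc(O)c1 | target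

**Step count**
Total step count: 8. Longest linear sequence: 6 steps (steps 1, 2, 4, 5, 7, 8); steps 3 and 6 are one-step side branches.

**Three steps most likely to fail**

Step 4 (proposed new method). Risks are propargyl-to-allenyl isomerisation of the 1,4-diyne, migration of a 9-BBN ring bond instead of the primary alkyl group, and sluggish protodeboronation. The fallback uses known chemistry, sets out from 8 and from borane 9 (made from 5 as in step 4), and returns at 10. Iodination of the terminal alkyne of 8 (N-iodosuccinimide, AgNO3 cat., acetone) gives (5-iodopenta-1,4-diyn-1-yl)tri(propan-2-yl)silane F1. cis-Reduction of the iodoalkyne with diimide (2-nitrobenzenesulfonyl hydrazide, Et3N, THF/i-PrOH) gives [(4Z)-5-iodopent-4-en-1-yn-1-yl]tri(propan-2-yl)silane F2. A stereoretentive B-alkyl Suzuki–Miyaura coupling of F2 with 9 (PdCl2(dppf), AsPh3, K3PO4 aq., DMF/THF, rt) then delivers 10.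

Step 5. The risk is isomerisation of the skipped enyne to a vinylallene, or slow cleavage of the bulky silyl group under buffered fluoride. The fallback sets out from 10 and returns at 15, so it bypasses the free terminal alkyne 11. Desilylative iodination of 10 (AgF, N-iodosuccinimide 1.05 equiv, MeCN, 0 °C, dark, to spare the electron-rich arene) gives 1-[(8Z)-12-iodododec-8-en-11-yn-1-yl]-3,5-bis(methoxymethoxy)benzene F3. Diimide cis-reduction gives 1-[(8Z,11Z)-12-iodododeca-8,11-dien-1-yl]-3,5-bis(methoxymethoxy)benzene F4. B-alkyl Suzuki–Miyaura coupling of F4 with borane 14 (from 13 and 9-BBN; PdCl2(dppf), AsPh3, K3PO4 aq., DMF/THF, rt) gives 15 with both Z-alkenes retained.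

Step 7 (proposed new method). Risks are those of step 4 plus hydroboration of the 8Z alkene if free B–H is left. The fallback uses known chemistry, sets out from 11, and returns at 15. Borane 14 is cleaved with I2/NaOMe to tert-butyl{[(2S)-5-iodopentan-2-yl]oxy}dimethylsilane F5. Alkyne 11 is deprotonated (n-BuLi, THF, −78 °C) to {(4Z)-12-[3,5-bis(methoxymethoxy)phenyl]dodec-4-en-1-yn-1-yl}lithium F6. Alkylation of F6 with F5 (THF/DMPU, −78 to 0 °C) gives tert-butyl{[(2S,9Z)-17-[3,5-bis(methoxymethoxy)phenyl]heptadec-9-en-6-yn-2-yl]oxy}dimethylsilane F7. Semi-hydrogenation of F7 (H2, Pd/CaCO3 poisoned with Pb(OAc)2, quinoline, EtOAc) gives 15.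

**Further compounds**
F1 | step 4 | (5-iodopenta-1,4-diyn-1-yl)tri(propan-2-yl)silane | CC(C)[Si](C(C)C)(C(C)C)C#CCC#CI
F2 | step 4 | [(4Z)-5-iodopent-4-en-1-yn-1-yl]tri(propan-2-yl)silane | CC(C)[Si](C(C)C)(C(C)C)C#CC/C=C\I
F3 | step 5 | 1-[(8Z)-12-iodododec-8-en-11-yn-1-yl]-3,5-bis(methoxymethoxy)benzene | IC#CC/C=C\CCCCCCCc1cc(OCOC)cc(OCOC)c1
F4 | step 5 | 1-[(8Z,11Z)-12-iodododeca-8,11-dien-1-yl]-3,5-bis(methoxymethoxy)benzene | I/C=C\C/C=C\CCCCCCCc1cc(OCOC)cc(OCOC)c1
F5 | step 7 | tert-butyl{[(2S)-5-iodopentan-2-yl]oxy}dimethylsilane | C[C@H](O[Si](C)(C)C(C)(C)C)CCCI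
F6 | step 7 | {(4Z)-12-[3,5-bis(methoxymethoxy)phenyl]dodec-4-en-1-yn-1-yl}lithium | [Li]C#CC/C=C\CCCCCCCc1cc(OCOC)cc(OCOC)c1
F7 | step 7 | tert-butyl{[(2S,9Z)-17-[3,5-bis(methoxymethoxy)phenyl]heptadec-9-en-6-yn-2-yl]oxy}dimethylsilane | C[C@H](O[Si](C)(C)C(C)(C)C)CCCC#CC/C=C\CCCCCCCc1cc(OCOC)cc(OCOC)c1
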